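**Numbering.** 1 dimethoxy aldehyde, 2 dihydroxy aldehyde, 3 mono-silylated aldehyde, 4 acetonyl ylide, 5 enone, 6 saturated ketone, 7 alkenyl phenol (cyclisation precursor), 8 methyl acrylate, 9 alkylpalladium intermediate, 10 chroman enoate, 11 saturated ester, 12 methyl ketone intermediate, 13 tertiary alcohol, 14 C4 peroxide intermediate, 15 silylated chromanone, 16 target.

## Analysis of the target

Target 16 is (R)-7-bromo-6-hydroxy-2-(4-hydroxy-4-methylpentyl)-2-methylchroman-4-one. It is a benzene ring (C4a, C5–C8, C8a) fused to a dihydropyranone ring (O1, C2, C3, C4=O), with OH on C6, Br on C7, and on C2 a methyl group and the chain C1'–C4' that ends in the tertiary alcohol C4'(CH3)2OH. C2 is the only stereocentre: it is fully substituted (O1, C3, C1', CH3; CIP order O1 > C3 > C1' > CH3; R), so there is no second centre from which its configuration could be relayed. The difficulty is that C3 and C1' are both methylene groups that differ only further out, so the centre must be made by a reagent that distinguishes the two faces of a flat precursor. The sensitive groups are four. The C7–Br bond excludes hydrogenation over palladium, metal–halogen exchange and long-lived zerovalent palladium. The β-aryloxy ketone O1–C2–C3–C4=O can open under base by E1cB loss of the C8a phenoxide and so erase C2. The C6 hydroxyl is para to O1, a hydroquinone monoether that is easily oxidised when free. The tertiary alcohol ionises under strong acid. Bromine cannot be placed late with confidence, because C5 and C7 both flank the C6 oxygen. The strategy rests on one structural feature: C2 carries O1, a methyl group and the methylene C1'. This is the pattern left when the C8a hydroxyl adds to the substituted carbon of a 1,1-disubstituted alkene C2(=C1')CH3 held by the C3–C4 tether, and a metal on C1' can then build the chain.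

## Retrosynthetic reasoning

**16 ⇒ 15 (O–Si at C6).** The last operation is the unmasking of the C6 hydroxyl. Neither the quinone oxidant of the palladium step nor the hydroperoxide of the C–H oxidation would tolerate the free hydroquinone monoether, so the oxygen stays silylated from 3 to 15. Acidic fluoride is preferred to basic fluoride because base could open the O1–C2 bond of the finished pyranone.

**15 ⇒ 13 (C4=O back to C4H2).** The ketone is traced to a methylene group. C4 is the only benzylic C–H position of 13, since C2 has no hydrogen, so a radical C–H oxidation has a single site. The oxidation is placed late for three reasons: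
- a C4 ketone would be attacked by the methyl Grignard reagent;
- in the cyclisation precursor it would let the alkene slip into conjugation and close by an uncontrolled oxa-Michael addition;
- it would expose C2 to E1cB racemisation in every basic step.

**13 ⇒ 11 (two C4'–CH3 bonds).** The tertiary alcohol is cut to an ester whose carbonyl carbon is C4'. Twofold addition of a methyl Grignard reagent builds the chain terminus in one step and needs no protecting group on the new hydroxyl afterwards.

**11 ⇒ 10 (C2'–C3' saturation).** The saturated ester comes from the enoate 10 by conjugate reduction. A copper hydride is chosen because the aryl bromide rules out heterogeneous hydrogenation. The descriptor changes from S in 10 to R in 11 only because the CIP order of C1' and C3 changes; no bond at C2 is touched.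

**10 ⇒ 7 + 8 (O1–C2 and C1'–C2').** This is the central disconnection. Cutting O1–C2 and C1'–C2' together gives the achiral alkenyl phenol 7 and methyl acrylate 8. The stereocentre, the pyran ring and two chain carbons are then made in one catalytic operation from a flat alkene.
- Cutting C2–C3 or C2–C1' instead would require a preformed chiral tertiary ether.
- Cutting O1–C2 alone in an oxa-Michael sense would need the C4 ketone and gives no lever for face selection.

In the forward step a chiral divalent palladium complex must choose one alkene face, the alkylpalladium must be intercepted by 8, and the C–Br bond must stay intact.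

**7 ⇒ 6 (C2=C1').** The 1,1-disubstituted alkene is made from the methyl ketone 6 by methylenation with a phosphorus ylide. This places the double bond unambiguously, which a dehydration could not do.

**6 ⇒ 5 ⇒ 3 + 4 (C3–C4).** The ketone 6 comes from the enone 5 by conjugate reduction, again with a copper hydride for the sake of the bromide. Enone 5 comes from aldehyde 3 and the stabilised ylide 4. The aldehyde carbon becomes C4 and the ylide delivers C3, C2 and the C2 methyl group.

**3 ⇒ 2 ⇒ 1 (O–Si, O–CH3).** In 2 the hydroxyl next to the aldehyde is held in a hydrogen bond, so the other hydroxyl (the future C6 oxygen) can be silylated alone to give 3. Compound 2 comes from the commercial dimethoxy aldehyde 1 by cleavage of both methyl ethers. In 1 the bromine already sits para to the formyl group, at the carbon that becomes C7, so no bromination step is needed.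

## Alternatives that were turned down

**Alternative 1: the benzene ring is assembled by a Dötz benzannulation.**
- Disconnection: C8–C8a, C6–C7 and C5–C6. The ring is built from the pyranylidene chromium carbene A1, one of its carbonyl ligands and the ethynylboronate A2.
- Forward key step: on heating these combine to the boronate phenol A3. The carbene carbon becomes C8a, the exocyclic methylene becomes C5, CO becomes C6 and boron arrives on C7 next to the new hydroxyl.
- For it: the route is convergent, the later bromodeboronation would be unambiguous, and palladium never meets an aryl bromide. On that last point it is stronger than the chosen route.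
- Against it:
  - The benzannulation does not create C2. The tertiary ether must already be present in enantiopure form in A1, so the central problem is only moved to a lactone precursor.
  - A1 is a stoichiometric, delicate α-methylene carbene complex that needs several steps to make.
  - A3 is an air-sensitive hydroquinone monoether.
  - After A3 the route still needs bromodeboronation, phenol protection, Markovnikov hydration of the trisubstituted alkene, C4 oxidation and deprotection.
- Comparison: the chosen route makes C2, the pyran ring and two chain carbons in one catalytic step from a five-step precursor, and it buys the bromine regiochemistry with the starting material.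

**Alternative 2: the pyranone ring is closed by a stereoretentive carbene insertion.**
- Disconnection: C2–C3.
- Forward key step: the diazoketone A4 loses nitrogen on a dirhodium carboxylate catalyst and the carbene at C3 inserts into the tertiary C2–H bond, giving the protected chromanone A5.
- For it: the stereocentre comes from a secondary carbinol, which is easy to obtain in high enantiomeric purity. Concerted insertion retains configuration. C4 is already a ketone, so no benzylic oxidation is needed. On the source of chirality and on oxidation level it is stronger than the chosen route.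
- Against it:
  - The insertion must form a six-membered ring at a hindered tertiary C–H bond. It competes with attack of the carbene on O1 (a five-membered oxonium ylide and a 1,2-shift to a benzofuranone, which would also scramble C2) and with addition to the arene. The substrate, not a ligand, decides this contest.
  - A4 needs a separately made chiral side-chain alcohol, an aryl ether formation beside an ortho acyl group, diazomethane chemistry and two different silyl groups.
- Comparison: the step count is no shorter than the chosen route. The chosen route puts its risk into a catalyst-controlled step with a close known analogue.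

**Alternative 3: phenol spirocyclisation followed by a dienone–phenol shift.**
- Disconnection: C8a–O1 and C4–C4a. The phenol A7 would come from (R)-linalool A6 by hydroboration and B-alkyl Suzuki coupling.
- Forward key step: a hypervalent iodine oxidant turns A7 into the spirodienone A8, and a strong Lewis acid then shifts C4 from the spiro carbon to its neighbour to give the chromanol A9.
- For it: the stereocentre is bought, the C2–O bond is never broken, no chiral catalyst is needed, and the chroman is reached in fewer steps than in the chosen route. On these points it is stronger.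
- Against it:
  - In A8 the two carbons next to the spiro centre differ only by a remote bromine, so C4 can migrate to either and give the 7-bromo or the 5-bromo chroman.
  - The Lewis acid acts on a tertiary ether beside a trisubstituted alkene, so ionisation at C2 (loss of configuration) and cation–olefin cyclisation are open.
  - The enantiomeric purity of A6 sets a ceiling.
  - After A9 the route still needs phenol protection, alkene hydration, C4 oxidation and deprotection.
- Comparison: the chosen route fixes the bromine position from the start, takes its enantiomeric purity from a catalyst, keeps carbocations away from C2, and brings the chain in at the ester level, one step from the tertiary alcohol.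

Key step: step 6

Assumption: the (S,S)-configured benzyl ligand is taken to direct oxygen to the Re face of the alkene, by analogy with closely related 2-(3-methylbut-3-enyl)phenols. The sense would be confirmed on 10, and the mirror-image ligand would be used if the opposite sense were found.

## Route

Step 1
Reactants: 1 4-bromo-2,5-dimethoxybenzaldehyde
Product: 2 4-bromo-2,5-dihydroxybenzaldehyde
Conditions: BBr3 (3 equiv), CH2Cl2, −78 °C to rt; then H2O
Reagents that add atoms: none
Why: Aryl methyl ether cleavage: BBr3 binds each methoxy oxygen and bromide attacks the methyl group in an SN2 step; the aldehyde and the C–Br bond are unchanged and the aryl borates hydrolyse on work-up.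

Step 2
Reactants: 2 4-bromo-2,5-dihydroxybenzaldehyde
Product: 3 4-bromo-5-(tert-butyldimethylsilyloxy)-2-hydroxybenzaldehyde
Conditions: TBSCl (1.05 equiv), imidazole (2 equiv), CH2Cl2, 0 °C
Reagents that add atoms: tert-butyldimethylsilyl chloride, CC(C)(C)[Si](C)(C)Cl
Why: Phenol silylation; the C2 hydroxyl (benzaldehyde numbering) is tied up in a hydrogen bond to the formyl group and is the weaker nucleophile, so one equivalent of silyl chloride should go to the free C5 hydroxyl, the future C6 oxygen.

Step 3
Reactants: 3 4-bromo-5-(tert-butyldimethylsilyloxy)-2-hydroxybenzaldehyde; 4 1-(triphenylphosphoranylidene)propan-2-one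
Product: 5 (3E)-4-[4-bromo-5-(tert-butyldimethylsilyloxy)-2-hydroxyphenyl]but-3-en-2-one
Conditions: 4 (1.2 equiv), toluene, 80 °C
Reagents that add atoms: none
Why: Wittig reaction of a stabilised ylide, which gives the E-enone under thermodynamic control; the neutral medium leaves the free phenol and the aryl silyl ether alone.

Step 4
Reactants: 5 (3E)-4-[4-bromo-5-(tert-butyldimethylsilyloxy)-2-hydroxyphenyl]but-3-en-2-one
Product: 6 4-[4-bromo-5-(tert-butyldimethylsilyloxy)-2-hydroxyphenyl]butan-2-one
Conditions: [(Ph3P)CuH]6 (0.4 equiv), degassed toluene, H2O (5 equiv), rt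
Reagents that add atoms: none
Why: Conjugate reduction by the copper hydride hexamer: the soft hydride adds to the β-carbon and the copper enolate is protonated by the phenol or by water; the C–Br bond, the silyl ether and the carbonyl group are not reduced, which is why this reagent is preferred to hydrogenation over palladium.

Step 5
Reactants: 6 4-[4-bromo-5-(tert-butyldimethylsilyloxy)-2-hydroxyphenyl]butan-2-one
Product: 7 5-bromo-4-(tert-butyldimethylsilyloxy)-2-(3-methylbut-3-en-1-yl)phenol
Conditions: Ph3PCH3Br (3.3 equiv), NaN(SiMe3)2 (3.0 equiv), THF, 0 °C; then 6, 0 °C to rt; aq. NH4Cl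
Reagents that add atoms: methyltriphenylphosphonium bromide, C[P+](c1ccccc1)(c1ccccc1)c1ccccc1.[Br-] (turned in the flask into methylenetriphenylphosphorane, C=P(c1ccccc1)(c1ccccc1)c1ccccc1)
Why: Wittig methylenation; the first equivalent of ylide deprotonates the phenol (which also opens any ring-closed hemiketal form of 6) and further ylide converts the ketone into the 1,1-disubstituted alkene; an alkoxide-free ylide at low temperature is used to keep the aryl silyl ether in place.

Step 6
Reactants: 7 5-bromo-4-(tert-butyldimethylsilyloxy)-2-(3-methylbut-3-en-1-yl)phenol; 8 methyl acrylate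
Product: 10 methyl (2E)-4-[(2S)-7-bromo-6-(tert-butyldimethylsilyloxy)-2-methylchroman-2-yl]but-2-enoate, via alkylpalladium trifluoroacetate 9 (not isolated)
Conditions: Pd(OCOCF3)2 (10 mol%), (S)-2,2'-bis[(4S)-4-benzyl-4,5-dihydrooxazol-2-yl]-1,1'-binaphthyl (40 mol%), p-benzoquinone (4 equiv), 8 (5 equiv), CH2Cl2, rt
Reagents that add atoms: none
Why: Divalent palladium carrying the C2-symmetric bis(oxazoline) ligand binds the 1,1-disubstituted alkene of 7, and the phenol oxygen adds to the substituted alkene carbon in a 6-exo-trig oxypalladation that forms O1–C2 and closes the pyran ring. C2 is set in this event by the ligand, which must direct oxygen to the Re face of that carbon (CIP order CH2CH2Ar > =CH2 > CH3) to give the S descriptor of 9 and 10, the same spatial arrangement as R in 16. The primary alkylpalladium 9 has no β-hydrogen because C2 is quaternary, so it lives until it inserts methyl acrylate 8 with carbon going to the β-position (C1'–C2' bond), and β-hydride elimination then releases the E-enoate. The zerovalent palladium left behind is returned to divalent palladium by p-benzoquinone. The closest known reaction type is the enantioselective domino Wacker–Heck reaction of 2-(3-methylbut-3-enyl)phenols with acrylates under this catalyst system. The step needs face selectivity at the alkene (ligand), a single nucleophile (the other oxygen is silylated, which also stops quinone formation) and inertness of the C–Br bond, which the absence of phosphine, room temperature and fast reoxidation should secure. Any Z-enoate converges with the E-isomer in step 7.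

Step 7
Reactants: 10 methyl (2E)-4-[(2S)-7-bromo-6-(tert-butyldimethylsilyloxy)-2-methylchroman-2-yl]but-2-enoate
Product: 11 methyl 4-[(2R)-7-bromo-6-(tert-butyldimethylsilyloxy)-2-methylchroman-2-yl]butanoate
Conditions: [(Ph3P)CuH]6 (0.5 equiv), degassed toluene, H2O (5 equiv), rt
Reagents that add atoms: none
Why: Conjugate reduction of the enoate by the copper hydride hexamer (1,4-hydride addition, then protonation of the copper enolate); the C–Br bond and the silyl ether are untouched, and the change from S to R is a change of CIP ranking only.

Step 8
Reactants: 11 methyl 4-[(2R)-7-bromo-6-(tert-butyldimethylsilyloxy)-2-methylchroman-2-yl]butanoate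
Product: 13 5-[(2R)-7-bromo-6-(tert-butyldimethylsilyloxy)-2-methylchroman-2-yl]-2-methylpentan-2-ol, via methyl ketone 12 (not isolated)
Conditions: MeMgBr (4 equiv), THF, 0 °C to rt; aq. NH4Cl
Reagents that add atoms: methylmagnesium bromide, C[Mg]Br
Why: Twofold Grignard addition to the ester through the methyl ketone 12, which is more electrophilic than the ester and is consumed at once; MeMgBr does not exchange with the aryl bromide at this temperature and the aryl silyl ether is stable to it.

Step 9
Reactants: 13 5-[(2R)-7-bromo-6-(tert-butyldimethylsilyloxy)-2-methylchroman-2-yl]-2-methylpentan-2-ol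
Product: 15 (2R)-7-bromo-6-(tert-butyldimethylsilyloxy)-2-(4-hydroxy-4-methylpentyl)-2-methylchroman-4-one, via C4 tert-butyl peroxide 14 (not isolated)
Conditions: tBuOOH (70% in H2O, 5 equiv), Rh2(caprolactamate)4 (1 mol%), NaHCO3 (0.5 equiv), 1,2-dichloroethane, 40 °C
Reagents that add atoms: tert-butyl hydroperoxide, CC(C)(C)OO
Why: Catalytic benzylic C–H oxidation: the dirhodium caprolactamate turns tBuOOH into tBuOO• radicals, which abstract hydrogen from C4, the only benzylic C–H position of 13, and the benzylic radical is trapped as the mixed peroxide 14, which loses tBuOH to give the aryl ketone; the silyl ether protects the hydroquinone oxygen, the tertiary alcohol has no carbinol hydrogen, and C2 is not involved.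

Step 10
Reactants: 15 (2R)-7-bromo-6-(tert-butyldimethylsilyloxy)-2-(4-hydroxy-4-methylpentyl)-2-methylchroman-4-one
Product: 16 (2R)-7-bromo-6-hydroxy-2-(4-hydroxy-4-methylpentyl)-2-methylchroman-4-one
Conditions: HF·pyridine, THF/pyridine, 0 °C to rt
Reagents that add atoms: none
Why: Cleavage of the aryl silyl ether by fluoride, driven by the Si–F bond; the buffered acidic medium avoids phenoxide and enolate formation and so the E1cB opening of the pyranone ring, which keeps C2 intact, and it is too mild to ionise the tertiary alcohol.

## Compound list

1 | 4-bromo-2,5-dimethoxybenzaldehyde | COc1cc(C=O)c(OC)cc1Br | starting material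
2 | 4-bromo-2,5-dihydroxybenzaldehyde | Oc1cc(C=O)c(O)cc1Br | intermediate
3 | 4-bromo-5-(tert-butyldimethylsilyloxy)-2-hydroxybenzaldehyde | CC(C)(C)[Si](C)(C)Oc1cc(C=O)c(O)cc1Br | intermediate
4 | 1-(triphenylphosphoranylidene)propan-2-one | CC(=O)C=P(c1ccccc1)(c1ccccc1)c1ccccc1 | starting material
5 | (3E)-4-[4-bromo-5-(tert-butyldimethylsilyloxy)-2-hydroxyphenyl]but-3-en-2-one | CC(=O)/C=C/c1cc(O[Si](C)(C)C(C)(C)C)c(Br)cc1O | intermediate
6 | 4-[4-bromo-5-(tert-butyldimethylsilyloxy)-2-hydroxyphenyl]butan-2-one | CC(=O)CCc1cc(O[Si](C)(C)C(C)(C)C)c(Br)cc1O | intermediate
7 | 5-bromo-4-(tert-butyldimethylsilyloxy)-2-(3-methylbut-3-en-1-yl)phenol | C=C(C)CCc1cc(O[Si](C)(C)C(C)(C)C)c(Br)cc1O | intermediate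
8 | methyl acrylate | C=CC(=O)OC | starting material
9 | {[(2S)-7-bromo-6-(tert-butyldimethylsilyloxy)-2-methylchroman-2-yl]methyl}palladium trifluoroacetate (chiral ligand on palladium left out) | FC(F)(F)C(=O)O[Pd]C[C@]1(C)CCc2cc(O[Si](C)(C)C(C)(C)C)c(Br)cc2O1 | intermediate (not isolated)
10 | methyl (2E)-4-[(2S)-7-bromo-6-(tert-butyldimethylsilyloxy)-2-methylchroman-2-yl]but-2-enoate | COC(=O)/C=C/C[C@]1(C)CCc2cc(O[Si](C)(C)C(C)(C)C)c(Br)cc2O1 | intermediate
11 | methyl 4-[(2R)-7-bromo-6-(tert-butyldimethylsilyloxy)-2-methylchroman-2-yl]butanoate | COC(=O)CCC[C@]1(C)CCc2cc(O[Si](C)(C)C(C)(C)C)c(Br)cc2O1 | intermediate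
12 | 5-[(2R)-7-bromo-6-(tert-butyldimethylsilyloxy)-2-methylchroman-2-yl]pentan-2-one | CC(=O)CCC[C@]1(C)CCc2cc(O[Si](C)(C)C(C)(C)C)c(Br)cc2O1 | intermediate (not isolated)
13 | 5-[(2R)-7-bromo-6-(tert-butyldimethylsilyloxy)-2-methylchroman-2-yl]-2-methylpentan-2-ol | CC(C)(O)CCC[C@]1(C)CCc2cc(O[Si](C)(C)C(C)(C)C)c(Br)cc2O1 | intermediate
14 | 5-[(2R)-7-bromo-4-(tert-butylperoxy)-6-(tert-butyldimethylsilyloxy)-2-methylchroman-2-yl]-2-methylpentan-2-ol (both C4 epimers) | CC(C)(O)CCC[C@]1(C)CC(OOC(C)(C)C)c2cc(O[Si](C)(C)C(C)(C)C)c(Br)cc2O1 | intermediate (not isolated)
15 | (2R)-7-bromo-6-(tert-butyldimethylsilyloxy)-2-(4-hydroxy-4-methylpentyl)-2-methylchroman-4-one | CC(C)(O)CCC[C@]1(C)CC(=O)c2cc(O[Si](C)(C)C(C)(C)C)c(Br)cc2O1 | intermediate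
16 | (2R)-7-bromo-6-hydroxy-2-(4-hydroxy-4-methylpentyl)-2-methylchroman-4-one | CC(C)(O)CCC[C@]1(C)CC(=O)c2cc(O)c(Br)cc2O1 | target

## Step count and risks

Total: 10 steps. Longest linear sequence: 10 steps, from 1 to 16; 4 and 8 are bought.

**Step 6 (key step).**
- What may go wrong: capture of the alkylpalladium by the acrylate may be slow. Protonolysis of the C–Pd bond, or insertion of accumulated zerovalent palladium into the C–Br bond, could then compete. Face selection by the ligand could also be lower than hoped with this bromo-substituted phenol.
- Fallback, from 7 back to 10: the second half of the domino is changed from alkene insertion to the faster CO insertion. The same palladium–ligand system with p-benzoquinone under CO (1 atm) in MeOH should give methyl 2-[(2S)-7-bromo-6-(tert-butyldimethylsilyloxy)-2-methylchroman-2-yl]acetate F1. Reduction with iBu2AlH at −78 °C should give 2-[(2S)-7-bromo-6-(tert-butyldimethylsilyloxy)-2-methylchroman-2-yl]acetaldehyde F2. A Wittig reaction with methyl (triphenylphosphoranylidene)acetate then rejoins the route at 10.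

**Step 9.**
- What may go wrong: the radical oxidation may stall at partial conversion or at the peroxide stage, or the electron-rich ring may be oxidised with loss of the silyl group.
- Fallback, from 13 back to 15: the C–H oxidation is replaced by a dehydrogenation–hydration sequence. DDQ in hot dioxane should give 5-[(2R)-7-bromo-6-(tert-butyldimethylsilyloxy)-2-methyl-2H-chromen-2-yl]-2-methylpentan-2-ol F3. Mukaiyama hydration (Co(acac)2, PhSiH3, O2) places oxygen at the benzylic carbon and should give 5-[(2R)-7-bromo-6-(tert-butyldimethylsilyloxy)-4-hydroxy-2-methylchroman-2-yl]-2-methylpentan-2-ol F4. MnO2 then oxidises the benzylic alcohol to 15.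

**Step 5.**
- What may go wrong: the phenoxide formed under the ylide conditions may cause silyl transfer or silyl loss, and enolisation of the ketone may leave the conversion incomplete.
- Fallback, from 6 back to 7: a Peterson olefination in two stages. Me3SiCH2MgCl (3 equiv, with CeCl3) adds to the ketone to give 5-bromo-4-(tert-butyldimethylsilyloxy)-2-[3-hydroxy-3-methyl-4-(trimethylsilyl)butyl]phenol F5. A catalytic amount of p-toluenesulfonic acid in CH2Cl2 at 0 °C then eliminates the β-hydroxysilane to 7 without strong base.

**Step 2.**
- What may go wrong: silylation may be unselective, with some reaction at the chelated hydroxyl or at both hydroxyls.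
- Fallback, from 2 back to 3: both hydroxyls are silylated with excess TBSCl and imidazole to give 4-bromo-2,5-bis(tert-butyldimethylsilyloxy)benzaldehyde F6. The silyl ether ortho to the formyl group is the more labile one, because its phenoxide is stabilised by the aldehyde, and it is removed selectively with K2CO3 in MeOH at 0 °C.

**Step 7.**
- What may go wrong: the enoate may be reduced only slowly, with incomplete conversion or some 1,2-reduction.
- Fallback, from 10 back to 13: the order of the two operations is reversed. MeMgBr with CeCl3 adds twice to the ester carbonyl to give (3E)-5-[(2S)-7-bromo-6-(tert-butyldimethylsilyloxy)-2-methylchroman-2-yl]-2-methylpent-3-en-2-ol F7. Its now unpolarised alkene is reduced by diimide (from 2-nitrobenzenesulfonylhydrazide and Et3N), which does not touch the C–Br bond, to give 13.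

## Further compounds

F1 | step 6 | methyl 2-[(2S)-7-bromo-6-(tert-butyldimethylsilyloxy)-2-methylchroman-2-yl]acetate | COC(=O)C[C@]1(C)CCc2cc(O[Si](C)(C)C(C)(C)C)c(Br)cc2O1
F2 | step 6 | 2-[(2S)-7-bromo-6-(tert-butyldimethylsilyloxy)-2-methylchroman-2-yl]acetaldehyde | O=CC[C@]1(C)CCc2cc(O[Si](C)(C)C(C)(C)C)c(Br)cc2O1
F3 | step 9 | 5-[(2R)-7-bromo-6-(tert-butyldimethylsilyloxy)-2-methyl-2H-chromen-2-yl]-2-methylpentan-2-ol | CC(C)(O)CCC[C@]1(C)C=Cc2cc(O[Si](C)(C)C(C)(C)C)c(Br)cc2O1
F4 | step 9 | 5-[(2R)-7-bromo-6-(tert-butyldimethylsilyloxy)-4-hydroxy-2-methylchroman-2-yl]-2-methylpentan-2-ol (both C4 epimers) | CC(C)(O)CCC[C@]1(C)CC(O)c2cc(O[Si](C)(C)C(C)(C)C)c(Br)cc2O1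
F5 | step 5 | 5-bromo-4-(tert-butyldimethylsilyloxy)-2-[3-hydroxy-3-methyl-4-(trimethylsilyl)butyl]phenol (racemic) | C[Si](C)(C)CC(C)(O)CCc1cc(O[Si](C)(C)C(C)(C)C)c(Br)cc1O
F6 | step 2 | 4-bromo-2,5-bis(tert-butyldimethylsilyloxy)benzaldehyde | CC(C)(C)[Si](C)(C)Oc1cc(C=O)c(O[Si](C)(C)C(C)(C)C)cc1Br
F7 | step 7 | (3E)-5-[(2S)-7-bromo-6-(tert-butyldimethylsilyloxy)-2-methylchroman-2-yl]-2-methylpent-3-en-2-ol | CC(C)(O)/C=C/C[C@]1(C)CCc2cc(O[Si](C)(C)C(C)(C)C)c(Br)cc2O1
A1 | alternative 1 | pentacarbonyl[(6R)-6-methyl-3-methylidene-6-(4-methylpent-3-en-1-yl)oxan-2-ylidene]chromium | CC(C)=CCC[C@]1(C)CCC(=C)C(=[Cr](=C=O)(=C=O)(=C=O)(=C=O)=C=O)O1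
A2 | alternative 1 | 2-ethynyl-4,4,5,5-tetramethyl-1,3,2-dioxaborolane | C#CB1OC(C)(C)C(C)(C)O1
A3 | alternative 1 | (R)-2-methyl-2-(4-methylpent-3-en-1-yl)-7-(4,4,5,5-tetramethyl-1,3,2-dioxaborolan-2-yl)chroman-6-ol | CC(C)=CCC[C@]1(C)CCc2cc(O)c(B3OC(C)(C)C(C)(C)O3)cc2O1
A4 | alternative 2 | 1-[4-bromo-5-(tert-butyldimethylsilyloxy)-2-{[(2R)-6-methyl-6-(triethylsilyloxy)heptan-2-yl]oxy}phenyl]-2-diazoethan-1-one | CC(C)(O[Si](CC)(CC)CC)CCC[C@@H](C)Oc1cc(Br)c(O[Si](C)(C)C(C)(C)C)cc1C(=O)C=[N+]=[N-]
A5 | alternative 2 | (R)-7-bromo-6-(tert-butyldimethylsilyloxy)-2-methyl-2-[4-methyl-4-(triethylsilyloxy)pentyl]chroman-4-one | CC(C)(O[Si](CC)(CC)CC)CCC[C@]1(C)CC(=O)c2cc(O[Si](C)(C)C(C)(C)C)c(Br)cc2O1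
A6 | alternative 3 | (R)-linalool, (3R)-3,7-dimethylocta-1,6-dien-3-ol | CC(C)=CCC[C@@](C)(O)C=C
A7 | alternative 3 | 2-bromo-4-[(3R)-3-hydroxy-3,7-dimethyloct-6-en-1-yl]phenol | CC(C)=CCC[C@@](C)(O)CCc1ccc(O)c(Br)c1
A8 | alternative 3 | (2R)-7-bromo-2-methyl-2-(4-methylpent-3-en-1-yl)-1-oxaspiro[4.5]deca-6,9-dien-8-one (spiro centre undefined) | CC(C)=CCC[C@]1(C)CCC2(C=CC(=O)C(Br)=C2)O1
A9 | alternative 3 | (R)-7-bromo-2-methyl-2-(4-methylpent-3-en-1-yl)chroman-6-ol | CC(C)=CCC[C@]1(C)CCc2cc(O)c(Br)cc2O1
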